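**Plan**
- Retrosynthesis: the 2′-phenol is masked as a methoxymethyl ether and a chlorine is placed at C5 as a removable steering group. Ring C is then cut in one operation at O1–C8a, C4–C4a and O1–C2, giving a ring A aryne and a ring B 2-arylacrylic acid.
- Enabling feature: C4a and C8a are adjacent carbons of ring A that carry the C4 acyl carbon and O1, the two ends of a carboxyl C–O bond, so an aryne spanning C4a–C8a can take up a carboxylic acid whole.
- Forward order: ring A is built up to the chlorinated, prenylated ortho-silyl aryl triflate (steps 1–5) and ring B to the acrylic acid (steps 6–9). Step 10 joins them and closes ring C.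
- Stereochemistry: C3 is formed racemic. After dechlorination, asymmetric transfer hydrogenation with dynamic kinetic resolution using RuCl[(S,S)-TsDPEN](p-cymene) fixes C3 as S in the cis-(3S,4S) alcohol; C4 is then re-oxidised and the acetal removed.

Key step: step 10

Remark: the target SMILES corresponds to the (3S) configuration (CIP order at C3: C4 > C2 > C1′ > H). Chromanone numbering is used for all bicyclic compounds.

**Route**

Step 1
Reactants: 1 2-chloro-4-methoxyphenol
Product: 2 2-bromo-6-chloro-4-methoxyphenol
Conditions: NBS (1.0 equiv), i-Pr2NH (10 mol %), CH2Cl2, 0 °C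
Reagents that add atoms: N-bromosuccinimide, O=C1CCC(=O)N1Br
Why: Electrophilic aromatic bromination, in which the free hydroxyl outranks methoxy as director and, with the para position and one ortho position occupied, sends bromine to the only open position ortho to OH.

Step 2
Reactants: 2 2-bromo-6-chloro-4-methoxyphenol
Product: 5 tert-butyl[2-chloro-4-methoxy-6-(trimethylsilyl)phenoxy]dimethylsilane, via O-trimethylsilyl ether 3 (not isolated), via lithium phenoxide 4 (not isolated)
Conditions: HMDS, THF, 70 °C, then evaporate; n-BuLi, THF, −78 °C; TBSOTf, −78 → 0 °C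
Reagents that add atoms: hexamethyldisilazane, C[Si](C)(C)N[Si](C)(C)C; tert-butyldimethylsilyl triflate, CC(C)(C)[Si](C)(C)OS(=O)(=O)C(F)(F)F
Why: O-silylation, bromine–lithium exchange (chlorine does not exchange at −78 °C) and retro-Brook O→C silyl shift should place the trimethylsilyl group on carbon, and the liberated phenoxide is capped in the same flask by O-silylation with the silyl triflate.

Step 3
Reactants: 5 tert-butyl[2-chloro-4-methoxy-6-(trimethylsilyl)phenoxy]dimethylsilane; 6 prenyl bromide (1-bromo-3-methylbut-2-ene)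
Product: 9 tert-butyl[2-chloro-4-methoxy-3-(3-methylbut-2-en-1-yl)-6-(trimethylsilyl)phenoxy]dimethylsilane, via aryllithium 7 (not isolated), via arylcopper 8 (not isolated)
Conditions: s-BuLi, THF, −78 °C; CuBr·SMe2 (1.1 equiv), −78 °C; 6, −78 → 0 °C
Reagents that add atoms: none
Why: Directed ortho-metalation should occur only at the C–H flanked by chlorine and methoxy (the other ring hydrogen sits beside the bulky silyl group and the silyloxy group has no free ortho position), and transmetalation to monovalent copper both suppresses loss of LiCl from the ortho-chloro aryllithium and gives SN2 allylation at the primary carbon of prenyl bromide.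

Step 4
Reactants: 9 tert-butyl[2-chloro-4-methoxy-3-(3-methylbut-2-en-1-yl)-6-(trimethylsilyl)phenoxy]dimethylsilane
Product: 10 2-chloro-4-methoxy-3-(3-methylbut-2-en-1-yl)-6-(trimethylsilyl)phenol
Conditions: TBAF, AcOH (1:1), THF, 0 °C
Reagents that add atoms: none
Why: Fluoride-mediated cleavage of the aryl silyl ether is fast at the Si–O bond, while the acetic acid buffer keeps the aryl–silicon bond and the olefin untouched.

Step 5
Reactants: 10 2-chloro-4-methoxy-3-(3-methylbut-2-en-1-yl)-6-(trimethylsilyl)phenol
Product: 11 2-chloro-4-methoxy-3-(3-methylbut-2-en-1-yl)-6-(trimethylsilyl)phenyl trifluoromethanesulfonate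
Conditions: Tf2O, pyridine, CH2Cl2, 0 °C
Reagents that add atoms: trifluoromethanesulfonic anhydride, O=S(=O)(OS(=O)(=O)C(F)(F)F)C(F)(F)F
Why: O-sulfonylation of the phenol, the standard last step towards ortho-silyl aryl triflates, and pyridine buffers the triflic acid so the prenyl group survives.

Step 6
Reactants: 12 2-bromo-5-methoxyphenol
Product: 13 1-bromo-4-methoxy-2-(methoxymethoxy)benzene
Conditions: MOMCl, i-Pr2NEt, CH2Cl2, 0 °C → rt
Reagents that add atoms: chloromethyl methyl ether, COCCl
Why: O-alkylation of the phenol (Williamson-type acetal ether formation) installs a group that withstands organolithiums, ylide, hydroxide and hot fluoride.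

Step 7
Reactants: 13 1-bromo-4-methoxy-2-(methoxymethoxy)benzene; 14 diethyl oxalate
Product: 16 ethyl 2-[4-methoxy-2-(methoxymethoxy)phenyl]-2-oxoacetate, via aryllithium 15 (not isolated)
Conditions: n-BuLi, THF, −78 °C; then cannulate into 14 (3 equiv), THF, −78 °C
Reagents that add atoms: none
Why: Bromine–lithium exchange gives an aryllithium stabilised by the ortho acetal oxygen, and inverse addition to excess oxalate stops at monoacylation because the tetrahedral adduct persists at −78 °C.

Step 8
Reactants: 16 ethyl 2-[4-methoxy-2-(methoxymethoxy)phenyl]-2-oxoacetate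
Product: 17 ethyl 2-[4-methoxy-2-(methoxymethoxy)phenyl]prop-2-enoate
Conditions: Ph3PCH3Br, KOt-Bu, THF, 0 °C → rt
Reagents that add atoms: methyltriphenylphosphonium bromide, C[P+](c1ccccc1)(c1ccccc1)c1ccccc1.[Br-]
Why: Wittig methylenation, selective for the ketone carbonyl of the α-keto ester, which is far more electrophilic than the ester carbonyl.

Step 9
Reactants: 17 ethyl 2-[4-methoxy-2-(methoxymethoxy)phenyl]prop-2-enoate
Product: 18 2-[4-methoxy-2-(methoxymethoxy)phenyl]prop-2-enoic acid
Conditions: LiOH, THF–H2O, rt; then cold 1 M HCl to pH 4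
Reagents that add atoms: lithium hydroxide, [Li+].[OH-]
Why: Ester saponification in the absence of alkoxide avoids conjugate addition to the acrylate, and the acetal is stable to base and to brief cold acidification at pH 4.

Step 10
Reactants: 11 2-chloro-4-methoxy-3-(3-methylbut-2-en-1-yl)-6-(trimethylsilyl)phenyl trifluoromethanesulfonate; 18 2-[4-methoxy-2-(methoxymethoxy)phenyl]prop-2-enoic acid
Product: 21 racemic 5-chloro-7-methoxy-3-[4-methoxy-2-(methoxymethoxy)phenyl]-6-(3-methylbut-2-en-1-yl)chroman-4-one, via aryne 19 (not isolated), via enone phenoxide 20 (not isolated)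
Conditions: CsF (4 equiv), 11 (1.5 equiv), THF, 125 °C, sealed tube
Reagents that add atoms: none
Why: Fluoride attack on silicon expels triflate and gives aryne 19; the carboxylate oxygen of deprotonated 18 adds to the aryne carbon remote from chlorine (future C8a), the aryl anion next to chlorine (future C4a) attacks the carboxyl carbon, and the four-membered adduct opens to ortho-acyl phenoxide 20, a net insertion of the aryne into the acyl C–O bond that forms O1–C8a and C4–C4a. Phenoxide 20 then closes ring C by 6-endo-trig oxa-Michael addition to the terminus of the α-aryl enone (O1–C2), and protonation of the enolate leaves C3 racemic, no control being sought here. The closest known reaction type is the fluoride-induced insertion of arynes into the C–O bond of carboxylic acids, which with acrylic acids continues to chroman-4-ones. The selectivity needed is the orientation of carboxylate addition: the inductively withdrawing chlorine flanking the triple bond distorts the aryne so that the remote carbon is the more electrophilic and the charge develops beside the halogen, whereas methoxy and prenyl, one position further away, exert only a weak bias. The high temperature favours acyl transfer by the aryl anion over its protonation to a simple aryl ester.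

Step 11
Reactants: 21 racemic 5-chloro-7-methoxy-3-[4-methoxy-2-(methoxymethoxy)phenyl]-6-(3-methylbut-2-en-1-yl)chroman-4-one
Product: 22 racemic 7-methoxy-3-[4-methoxy-2-(methoxymethoxy)phenyl]-6-(3-methylbut-2-en-1-yl)chroman-4-one
Conditions: Pd(OAc)2 (5 mol %), XPhos (10 mol %), HCO2Na (3 equiv), DMF–H2O, 80 °C
Reagents that add atoms: none
Why: Palladium-catalysed transfer hydrodehalogenation, in which zerovalent palladium on a bulky biarylphosphine inserts into the C–Cl bond activated by the ortho carbonyl, formate supplies hydride by decarboxylation, and the homogeneous catalyst should leave the trisubstituted olefin alone.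

Step 12
Reactants: 22 racemic 7-methoxy-3-[4-methoxy-2-(methoxymethoxy)phenyl]-6-(3-methylbut-2-en-1-yl)chroman-4-one
Product: 23 (3S,4S)-7-methoxy-3-[4-methoxy-2-(methoxymethoxy)phenyl]-6-(3-methylbut-2-en-1-yl)chroman-4-ol
Conditions: RuCl[(S,S)-TsDPEN](p-cymene) (3 mol %), HCO2H–Et3N (5:2), EtOAc, 40 °C
Reagents that add atoms: none
Why: Noyori-type asymmetric transfer hydrogenation under dynamic kinetic resolution: Et3N equilibrates the C3 epimers through the enol, and the (S,S) catalyst reduces the (3S) ketone faster and delivers hydride to the carbonyl face anti to the 3-aryl group, which should give the cis (3S,4S) alcohol (C4 as in the (S)-selective reduction of chroman-4-one) while the isolated olefin is inert.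

Step 13
Reactants: 23 (3S,4S)-7-methoxy-3-[4-methoxy-2-(methoxymethoxy)phenyl]-6-(3-methylbut-2-en-1-yl)chroman-4-ol
Product: 24 (3S)-7-methoxy-3-[4-methoxy-2-(methoxymethoxy)phenyl]-6-(3-methylbut-2-en-1-yl)chroman-4-one
Conditions: Dess–Martin periodinane, NaHCO3, CH2Cl2, 0 °C
Reagents that add atoms: none
Why: Dess–Martin oxidation of the benzylic alcohol under buffered, near-neutral conditions at low temperature removes the auxiliary C4 stereocentre without offering a base or strong acid that could enolise C3.

Step 14
Reactants: 24 (3S)-7-methoxy-3-[4-methoxy-2-(methoxymethoxy)phenyl]-6-(3-methylbut-2-en-1-yl)chroman-4-one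
Product: 25 (3S)-3-(2-hydroxy-4-methoxyphenyl)-7-methoxy-6-(3-methylbut-2-en-1-yl)chroman-4-one
Conditions: ZnBr2, n-PrSH, CH2Cl2, 0 °C, 10 min
Reagents that add atoms: none
Why: Lewis acid–thiol cleavage of the methoxymethyl acetal (ZnBr2 activates the acetal, the thiol takes up the methylene carbon) is complete within minutes at 0 °C, so neither enolisation at C3 nor addition to the prenyl olefin should compete.

**Compound list**

1 | 2-chloro-4-methoxyphenol | COc1ccc(O)c(Cl)c1 | starting material
2 | 2-bromo-6-chloro-4-methoxyphenol | COc1cc(Cl)c(O)c(Br)c1 | intermediate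
3 | (2-bromo-6-chloro-4-methoxyphenoxy)trimethylsilane (formed in the flask) | COc1cc(Cl)c(O[Si](C)(C)C)c(Br)c1 | intermediate
4 | lithium 2-chloro-4-methoxy-6-(trimethylsilyl)phenoxide (formed in the flask) | COc1cc(Cl)c([O-])c([Si](C)(C)C)c1.[Li+] | intermediate
5 | tert-butyl[2-chloro-4-methoxy-6-(trimethylsilyl)phenoxy]dimethylsilane | COc1cc([Si](C)(C)C)c(O[Si](C)(C)C(C)(C)C)c(Cl)c1 | intermediate
6 | prenyl bromide (1-bromo-3-methylbut-2-ene) | CC(C)=CCBr | starting material
7 | {3-[(tert-butyldimethylsilyl)oxy]-2-chloro-6-methoxy-4-(trimethylsilyl)phenyl}lithium (formed in the flask) | COc1cc([Si](C)(C)C)c(O[Si](C)(C)C(C)(C)C)c(Cl)c1[Li] | intermediate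
8 | {3-[(tert-butyldimethylsilyl)oxy]-2-chloro-6-methoxy-4-(trimethylsilyl)phenyl}copper (formed in the flask) | COc1cc([Si](C)(C)C)c(O[Si](C)(C)C(C)(C)C)c(Cl)c1[Cu] | intermediate
9 | tert-butyl[2-chloro-4-methoxy-3-(3-methylbut-2-en-1-yl)-6-(trimethylsilyl)phenoxy]dimethylsilane | COc1cc([Si](C)(C)C)c(O[Si](C)(C)C(C)(C)C)c(Cl)c1CC=C(C)C | intermediate
10 | 2-chloro-4-methoxy-3-(3-methylbut-2-en-1-yl)-6-(trimethylsilyl)phenol | COc1cc([Si](C)(C)C)c(O)c(Cl)c1CC=C(C)C | intermediate
11 | 2-chloro-4-methoxy-3-(3-methylbut-2-en-1-yl)-6-(trimethylsilyl)phenyl trifluoromethanesulfonate | COc1cc([Si](C)(C)C)c(OS(=O)(=O)C(F)(F)F)c(Cl)c1CC=C(C)C | intermediate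
12 | 2-bromo-5-methoxyphenol | COc1ccc(Br)c(O)c1 | starting material
13 | 1-bromo-4-methoxy-2-(methoxymethoxy)benzene | COCOc1cc(OC)ccc1Br | intermediate
14 | diethyl oxalate | CCOC(=O)C(=O)OCC | starting material
15 | [4-methoxy-2-(methoxymethoxy)phenyl]lithium (formed in the flask) | COCOc1cc(OC)ccc1[Li] | intermediate
16 | ethyl 2-[4-methoxy-2-(methoxymethoxy)phenyl]-2-oxoacetate | CCOC(=O)C(=O)c1ccc(OC)cc1OCOC | intermediate
17 | ethyl 2-[4-methoxy-2-(methoxymethoxy)phenyl]prop-2-enoate | C=C(C(=O)OCC)c1ccc(OC)cc1OCOC | intermediate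
18 | 2-[4-methoxy-2-(methoxymethoxy)phenyl]prop-2-enoic acid | C=C(C(=O)O)c1ccc(OC)cc1OCOC | intermediate
19 | 3-chloro-5-methoxy-4-(3-methylbut-2-en-1-yl)benzyne, triple bond C1–C2 (formed in the flask) | COC1=CC#CC(Cl)=C1CC=C(C)C | intermediate
20 | cesium 3-chloro-5-methoxy-2-{2-[4-methoxy-2-(methoxymethoxy)phenyl]prop-2-enoyl}-4-(3-methylbut-2-en-1-yl)phenoxide (formed in the flask) | C=C(C(=O)c1c([O-])cc(OC)c(CC=C(C)C)c1Cl)c1ccc(OC)cc1OCOC.[Cs+] | intermediate
21 | racemic 5-chloro-7-methoxy-3-[4-methoxy-2-(methoxymethoxy)phenyl]-6-(3-methylbut-2-en-1-yl)chroman-4-one | COc1ccc(C2COc3cc(OC)c(CC=C(C)C)c(Cl)c3C2=O)c(OCOC)c1 | intermediate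
22 | racemic 7-methoxy-3-[4-methoxy-2-(methoxymethoxy)phenyl]-6-(3-methylbut-2-en-1-yl)chroman-4-one | COc1ccc(C2COc3cc(OC)c(CC=C(C)C)cc3C2=O)c(OCOC)c1 | intermediate
23 | (3S,4S)-7-methoxy-3-[4-methoxy-2-(methoxymethoxy)phenyl]-6-(3-methylbut-2-en-1-yl)chroman-4-ol (cis) | COc1ccc([C@H]2COc3cc(OC)c(CC=C(C)C)cc3[C@H]2O)c(OCOC)c1 | intermediate
24 | (3S)-7-methoxy-3-[4-methoxy-2-(methoxymethoxy)phenyl]-6-(3-methylbut-2-en-1-yl)chroman-4-one | COc1ccc([C@H]2COc3cc(OC)c(CC=C(C)C)cc3C2=O)c(OCOC)c1 | intermediate
25 | (3S)-3-(2-hydroxy-4-methoxyphenyl)-7-methoxy-6-(3-methylbut-2-en-1-yl)chroman-4-one | COc1ccc([C@H]2COc3cc(OC)c(CC=C(C)C)cc3C2=O)c(O)c1 | target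

**Step count**

Total: 14 steps. Longest linear sequence: 10 steps (steps 1–5 and 10–14); the ring B branch is 4 steps (6–9).

**Steps most likely to fail**

Step 10. The aryl anion may be protonated before acyl transfer, leaving an aryl ester, or the acrylic acid may oligomerise at 125 °C. The fallback separates ring closure from the aryne insertion; it sets out from 13 and 11 and returns at 21. Bromide 13 is coupled under zerovalent palladium catalysis (Pd2(dba)3, XPhos, THF, 60 °C) with the Reformatsky reagent BrZnCH2CO2Et in a Negishi-type α-arylation to give ethyl 2-[4-methoxy-2-(methoxymethoxy)phenyl]acetate F1. Saponification (LiOH, THF–H2O, then pH 4) gives 2-[4-methoxy-2-(methoxymethoxy)phenyl]acetic acid F2. F2 and triflate 11 under CsF in THF at 125 °C should undergo the same chlorine-steered C–O insertion, now with a saturated acid that cannot polymerise, to give 1-[2-chloro-6-hydroxy-4-methoxy-3-(3-methylbut-2-en-1-yl)phenyl]-2-[4-methoxy-2-(methoxymethoxy)phenyl]ethan-1-one F3. Paraformaldehyde and Et2NH in MeOH at reflux then install the α-methylene group, giving 1-[2-chloro-6-hydroxy-4-methoxy-3-(3-methylbut-2-en-1-yl)phenyl]-2-[4-methoxy-2-(methoxymethoxy)phenyl]prop-2-en-1-one F4, which closes by oxa-Michael addition to 21.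

Step 11. A palladium hydride may reduce or shift the prenyl double bond, or oxidative addition at the doubly ortho-substituted chloride may stall. The fallback avoids any metal hydride; it sets out from 21 and returns at 22. Miyaura borylation (B2pin2, Pd2(dba)3, XPhos, KOAc, 1,4-dioxane, 100 °C) gives racemic 7-methoxy-3-[4-methoxy-2-(methoxymethoxy)phenyl]-6-(3-methylbut-2-en-1-yl)-5-(4,4,5,5-tetramethyl-1,3,2-dioxaborolan-2-yl)chroman-4-one F5. Its hindered, ortho-acyl carbon–boron bond should undergo base-mediated protodeboronation (aqueous K3PO4, 1,4-dioxane, 80 °C) to 22, racemisation at C3 being of no concern at this stage.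

Step 13. The C3 configuration may erode by enolisation of the newly formed α-aryl ketone during oxidation or work-up; the same process threatens step 14, which is why that step is kept short and cold. The fallback sets C3 by enantioselective protonation in place of reduction and re-oxidation; it sets out from 22 and returns at 24. Enolisation with LiN(SiMe3)2 (THF, −78 °C) and O-acylation with allyl chloroformate give allyl 7-methoxy-3-[4-methoxy-2-(methoxymethoxy)phenyl]-6-(3-methylbut-2-en-1-yl)-2H-chromen-4-yl carbonate F6. Palladium-catalysed decarboxylative enantioselective protonation (Pd2(dba)3, a tert-butyl-PHOX ligand, Meldrum's acid as proton donor and allyl acceptor, 1,4-dioxane, 40 °C) then delivers 24 under neutral conditions. The ligand antipode that leads to the (3S) ketone would be fixed in a small trial.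

**Further compounds**

F1 | step 10 | ethyl 2-[4-methoxy-2-(methoxymethoxy)phenyl]acetate | CCOC(=O)Cc1ccc(OC)cc1OCOC
F2 | step 10 | 2-[4-methoxy-2-(methoxymethoxy)phenyl]acetic acid | OC(=O)Cc1ccc(OC)cc1OCOC
F3 | step 10 | 1-[2-chloro-6-hydroxy-4-methoxy-3-(3-methylbut-2-en-1-yl)phenyl]-2-[4-methoxy-2-(methoxymethoxy)phenyl]ethan-1-one | COCOc1cc(OC)ccc1CC(=O)c1c(O)cc(OC)c(CC=C(C)C)c1Cl
F4 | step 10 | 1-[2-chloro-6-hydroxy-4-methoxy-3-(3-methylbut-2-en-1-yl)phenyl]-2-[4-methoxy-2-(methoxymethoxy)phenyl]prop-2-en-1-one | C=C(C(=O)c1c(O)cc(OC)c(CC=C(C)C)c1Cl)c1ccc(OC)cc1OCOC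
F5 | step 11 | racemic 7-methoxy-3-[4-methoxy-2-(methoxymethoxy)phenyl]-6-(3-methylbut-2-en-1-yl)-5-(4,4,5,5-tetramethyl-1,3,2-dioxaborolan-2-yl)chroman-4-one | COc1ccc(C2COc3cc(OC)c(CC=C(C)C)c(B4OC(C)(C)C(C)(C)O4)c3C2=O)c(OCOC)c1
F6 | step 13 | allyl 7-methoxy-3-[4-methoxy-2-(methoxymethoxy)phenyl]-6-(3-methylbut-2-en-1-yl)-2H-chromen-4-yl carbonate | C=CCOC(=O)OC1=C(c2ccc(OC)cc2OCOC)COc2cc(OC)c(CC=C(C)C)cc12
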